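The route builds the benzo ring of the 2,3-dihydrobenzofuran last, from a furan. In the target, O1 sits on C7a and the methoxy oxygen on the neighbouring C7. This 1,2-dioxygenated edge is what results when a terminal ynol ether, tied through O1–C2–C3 to C2 of a 2,4-disubstituted furan, is cycloisomerised by gold. One operation closes the dihydrofuran ring (C3a–C7a) and the benzene ring (C6–C7) and moves the furan oxygen to C7 as a phenol, with the propyl arm already at C5. The substrate is an open-chain syn ethynyl ether carrying both stereocentres, set beforehand by an auxiliary aldol between a furylacetyl imide and O-silyl vanillin.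

Key step: step 11

Remarks on the chemistry:
- Numbering follows the benzofuran (O1, C2, C3, C3a, C4–C7, C7a); C9 is the CH2O carbon on C3. TIPS = triisopropylsilyl (TIPSO = its ether oxygen), TBS = tert-butyldimethylsilyl, Tr = trityl.
- The C9 hydroxyl is carried through the alkoxide and gold chemistry as a trityl ether. A small silyl ether 1,3 to a potassium alkoxide could shift from oxygen to oxygen, and the trityl ether is later released without touching the three silyl ethers.
- The open-chain (1R,2S) syn arrangement corresponds to trans-(2R,3S) on the ring.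
- The (E) geometry written for the transient dichlorovinyl ether is assumed (anti addition); it is erased in the same step.

Step 1
Reactants: 1 allyl alcohol
Product: 2 allyl triisopropylsilyl ether
Conditions: TIPSCl, imidazole, CH2Cl2, 0 °C → rt
Reagents that add atoms: triisopropylsilyl chloride, CC(C)[Si](Cl)(C(C)C)C(C)C
Why: Silyl ether formation on a primary alcohol is routine and installs a group that should survive aqueous base, organolithium and mild acid later in the route.

Step 2
Reactants: 2 allyl triisopropylsilyl ether; 3 9-BBN (9-borabicyclo[3.3.1]nonane); 4 4-bromo-2-furaldehyde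
Product: 6 4-[3-(TIPSO)propyl]furan-2-carbaldehyde, via alkyl-9-BBN borane 5 (not isolated)
Conditions: 9-BBN, THF, 0 °C → rt; then 4, Pd(dppf)Cl2 (5 mol %), aq K3PO4, DMF, 50 °C
Reagents that add atoms: none
Why: Anti-Markovnikov hydroboration of the terminal alkene followed by B-alkyl Suzuki–Miyaura coupling should place the three-carbon chain on furan C4, the bromide being activated by the 2-formyl group and the aldehyde being added only after all B–H is consumed.

Step 3
Reactants: 6 4-[3-(TIPSO)propyl]furan-2-carbaldehyde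
Product: 7 {4-[3-(TIPSO)propyl]furan-2-yl}acetonitrile
Conditions: TosMIC, t-BuOK, DME, −50 → −20 °C; then MeOH, 65 °C
Reagents that add atoms: p-toluenesulfonylmethyl isocyanide (TosMIC), Cc1ccc(S(=O)(=O)C[N+]#[C-])cc1
Why: Van Leusen reductive cyanation should give the one-carbon-homologated nitrile (TosMIC adduct, oxazoline opening, deformylation by methanol, loss of sulfinate) and avoids a furfuryl halide, which would be open to SN2′ attack at furan C5.

Step 4
Reactants: 7 {4-[3-(TIPSO)propyl]furan-2-yl}acetonitrile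
Product: 8 {4-[3-(TIPSO)propyl]furan-2-yl}acetic acid
Conditions: NaOH, EtOH/H2O, 80 °C; then 1 M HCl to pH 3–4, 0 °C
Reagents that add atoms: water, O; sodium hydroxide, [Na+].[OH-]
Why: Alkaline nitrile hydrolysis of an activated heteroarylacetonitrile should give the acid, since the furan and the primary TIPS ether tolerate hot hydroxide and the acidification is kept cold and mild.

Step 5
Reactants: 8 {4-[3-(TIPSO)propyl]furan-2-yl}acetic acid; 9 (R)-4-benzyl-1,3-oxazolidin-2-one
Product: 11 (R)-4-benzyl-3-({4-[3-(TIPSO)propyl]furan-2-yl}acetyl)-1,3-oxazolidin-2-one, via mixed pivalic anhydride 10 (not isolated)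
Conditions: PivCl, Et3N, THF, −20 → 0 °C; then LiCl, 9, rt
Reagents that add atoms: pivaloyl chloride, CC(C)(C)C(Cl)=O (its acyl group stands only in intermediate 10)
Why: N-Acylation of the oxazolidinone through a mixed anhydride with LiCl/Et3N is a standard one-pot method for arylacetic acids and needs no strong base.

Step 6
Reactants: 12 vanillin
Product: 13 3-methoxy-4-(TIPSO)benzaldehyde
Conditions: TIPSCl, imidazole, DMF, rt
Reagents that add atoms: triisopropylsilyl chloride, CC(C)[Si](Cl)(C(C)C)C(C)C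
Why: Phenol silylation is routine, and the bulky TIPS group is chosen so that the aryl silyl ether does not hand its silyl group to alkoxides or fall to carbonate later.

Step 7
Reactants: 11 (R)-4-benzyl-3-({4-[3-(TIPSO)propyl]furan-2-yl}acetyl)-1,3-oxazolidin-2-one; 13 3-methoxy-4-(TIPSO)benzaldehyde
Product: 15 (R)-4-benzyl-3-[(2S,3R)-3-hydroxy-3-(3-methoxy-4-TIPSO-phenyl)-2-{4-[3-(TIPSO)propyl]furan-2-yl}propanoyl]-1,3-oxazolidin-2-one, via Z-dibutylboron enolate 14 (not isolated)
Conditions: Bu2BOTf, i-Pr2NEt, CH2Cl2, −78 → 0 °C; 13, −78 → 0 °C; pH 7 buffer, MeOH, H2O2, 0 °C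
Reagents that add atoms: dibutylboron triflate, CCCCB(CCCC)OS(=O)(=O)C(F)(F)F (boron stands only in intermediate 14)
Why: In this Evans syn-aldol the Z-boron enolate reacts through a closed Zimmerman–Traxler chair with the oxazolidinone carbonyl turned away from the enolate oxygen, so the aldehyde should add to the face opposite the (R)-benzyl group and set the α-carbon (S, future C3) and the carbinol carbon (R, future C2) as the syn pair.

Step 8
Reactants: 15 syn-aldol adduct
Product: 16 (1R,2S)-1-(3-methoxy-4-TIPSO-phenyl)-2-{4-[3-(TIPSO)propyl]furan-2-yl}propane-1,3-diol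
Conditions: LiBH4, THF, MeOH (1 equiv), 0 °C
Reagents that add atoms: none
Why: Reductive cleavage of the N-acyl oxazolidinone with borohydride should give the primary alcohol and release the auxiliary, and it removes the acidic α-furyl carbonyl proton so that neither stereocentre can epimerise or be lost by retro-aldol afterwards.

Step 9
Reactants: 16 (1R,2S)-diol
Product: 17 (1R,2S)-1-(3-methoxy-4-TIPSO-phenyl)-2-{4-[3-(TIPSO)propyl]furan-2-yl}-3-(trityloxy)propan-1-ol
Conditions: TrCl, Et3N, DMAP (cat.), CH2Cl2, rt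
Reagents that add atoms: trityl chloride, ClC(c1ccccc1)(c1ccccc1)c1ccccc1
Why: Tritylation is highly selective for the primary over the hindered secondary benzylic hydroxyl and gives an ether that cannot migrate to the neighbouring alkoxide of the next step.

Step 10
Reactants: 17 trityl ether alcohol; 18 trichloroethylene
Product: 21 (1R,2S)-1-(3-methoxy-4-TIPSO-phenyl)-2-{4-[3-(TIPSO)propyl]furan-2-yl}-3-(trityloxy)propyl ethynyl ether, via E-dichlorovinyl ether 19 (not isolated), via lithium alkynyl ether 20 (not isolated)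
Conditions: KH, THF, 0 °C → rt; Cl2C=CHCl, −50 °C → rt (dilute, Ar); n-BuLi (2.5 equiv), −78 → −40 °C; MeOH, −78 °C; cold NaHCO3 work-up, used at once
Reagents that add atoms: n-butyllithium, [Li]CCCC (lithium stands only in intermediate 20)
Why: In this dichlorovinyl ether route to ynol ethers the potassium alkoxide should add to dichloroacetylene formed in situ, and n-BuLi then effects elimination and Cl–Li exchange to the lithium alkynyl ether that methanol protonates; the C–O bond at the carbinol carbon is never broken, so its configuration is retained.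

Step 11
Reactants: 21 syn ethynyl ether
Product: 23 (2R,3S)-2-(3-methoxy-4-TIPSO-phenyl)-5-[3-(TIPSO)propyl]-3-(trityloxymethyl)-2,3-dihydro-1-benzofuran-7-ol, via fused oxepine 22 (not isolated)
Conditions: [JohnPhosAu(MeCN)]SbF6 (3 mol %), CH2Cl2 (0.02 M), 4 Å MS, −20 °C → rt
Reagents that add atoms: none
Why: Cationic gold(I) coordinates the ynol ether so that its oxygen-bearing carbon (future C7a) is attacked by furan C2 (future C3a), giving a cyclopropyl gold carbenoid whose furan ring opens to a (Z)-dienal carbene; the formyl oxygen adds to the carbene carbon, loss of gold gives oxepine 22, and this closes to the C6–C7 arene oxide and isomerises to phenol 23. The closest known reaction type is the gold-catalysed furan–yne phenol synthesis (Hashmi phenol synthesis), which is documented for furans tethered to ynol ethers and ynamides. The dihydrofuran ring (O1–C2–C3–C3a–C7a) closes by 5-exo-dig attack of the furan on the activated alkyne, and the benzene ring closes by 6π disrotatory electrocyclisation of the oxepine, which forms C6–C7. No stereocentre is created: C2 and C3 are carried through unchanged, and the syn open chain places the aryl and trityloxymethyl groups trans on the new ring, so the closure is unstrained. The step needs regioselective arene oxide opening and furan attack in preference to ionisation of the benzylic C2–O bond: breaking C6–O is favoured because the resulting cation is stabilised by O1 on C7a, which leaves the hydroxyl on C7, while the three-atom tether (fast 5-exo closure), the silyl cap on the para oxygen, the acid-free and silver-free catalyst and the low temperature disfavour C2–O heterolysis.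

Step 12
Reactants: 23 C7 phenol
Product: 24 (2R,3S)-7-methoxy-2-(3-methoxy-4-TIPSO-phenyl)-5-[3-(TIPSO)propyl]-3-(trityloxymethyl)-2,3-dihydro-1-benzofuran
Conditions: MeI, K2CO3, acetone, rt, Ar
Reagents that add atoms: iodomethane, CI
Why: Williamson methylation of the only free phenol under mild carbonate conditions should leave the aryl TIPS ether and the trityl ether intact.

Step 13
Reactants: 24 trityl ether
Product: 25 {(2R,3S)-7-methoxy-2-(3-methoxy-4-TIPSO-phenyl)-5-[3-(TIPSO)propyl]-2,3-dihydro-1-benzofuran-3-yl}methanol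
Conditions: CSA (0.2 equiv), MeOH/CH2Cl2 (1:1), 0 °C → rt; Et3N quench
Reagents that add atoms: none
Why: Acid-catalysed methanolysis of the trityl ether (SN1 loss of the trityl cation, trapped by methanol) is much faster than cleavage of primary or aryl TIPS ethers, so only the C9 hydroxyl should be released.

Step 14
Reactants: 26 p-coumaric acid
Product: 28 (E)-3-[4-(tert-butyldimethylsilyloxy)phenyl]prop-2-enoic acid, via bis-TBS coumarate 27 (not isolated)
Conditions: TBSCl (2.3 equiv), imidazole, DMF, rt; then AcOH/THF/H2O, rt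
Reagents that add atoms: tert-butyldimethylsilyl chloride, CC(C)(C)[Si](C)(C)Cl
Why: Bis-silylation followed by selective hydrolysis of the labile silyl ester is the usual way to mask the phenol of a hydroxycinnamic acid while leaving the acid free for coupling.

Step 15
Reactants: 25 C9 alcohol; 28 O-TBS p-coumaric acid
Product: 29 {(2R,3S)-7-methoxy-2-(3-methoxy-4-TIPSO-phenyl)-5-[3-(TIPSO)propyl]-2,3-dihydro-1-benzofuran-3-yl}methyl (E)-3-[4-(tert-butyldimethylsilyloxy)phenyl]prop-2-enoate
Conditions: EDC·HCl, DMAP, CH2Cl2, 0 °C → rt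
Reagents that add atoms: none
Why: Steglich esterification of the unhindered primary alcohol with the cinnamic acid should proceed without touching the E alkene or the silyl ethers.

Step 16
Reactants: 29 tris-silyl ester
Product: 30 [(2R,3S)-2-(4-hydroxy-3-methoxyphenyl)-5-(3-hydroxypropyl)-7-methoxy-2,3-dihydro-1-benzofuran-3-yl]methyl (E)-3-(4-hydroxyphenyl)prop-2-enoate (CNP0202924.1)
Conditions: HF·pyridine, pyridine/THF, 0 °C → rt
Reagents that add atoms: none
Why: Global desilylation with pyridine-buffered HF should remove the two aryl silyl ethers and the primary TIPS ether without hydrolysing the cinnamate ester or opening the benzylic ether.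

Compound list
1 | allyl alcohol | C=CCO | starting material
2 | allyl triisopropylsilyl ether | C=CCO[Si](C(C)C)(C(C)C)C(C)C | intermediate
3 | 9-borabicyclo[3.3.1]nonane (9-BBN) | B1C2CCCC1CCC2 | starting material
4 | 4-bromo-2-furaldehyde | O=Cc1cc(Br)co1 | starting material
5 | B-[3-(triisopropylsilyloxy)propyl]-9-BBN | CC(C)[Si](OCCCB1C2CCCC1CCC2)(C(C)C)C(C)C | intermediate
6 | 4-[3-(triisopropylsilyloxy)propyl]furan-2-carbaldehyde | O=Cc1cc(CCCO[Si](C(C)C)(C(C)C)C(C)C)co1 | intermediate
7 | {4-[3-(triisopropylsilyloxy)propyl]furan-2-yl}acetonitrile | N#CCc1cc(CCCO[Si](C(C)C)(C(C)C)C(C)C)co1 | intermediate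
8 | {4-[3-(triisopropylsilyloxy)propyl]furan-2-yl}acetic acid | O=C(O)Cc1cc(CCCO[Si](C(C)C)(C(C)C)C(C)C)co1 | intermediate
9 | (R)-4-benzyl-1,3-oxazolidin-2-one | O=C1N[C@H](Cc2ccccc2)CO1 | starting material
10 | mixed pivalic anhydride of acid 8 | CC(C)(C)C(=O)OC(=O)Cc1cc(CCCO[Si](C(C)C)(C(C)C)C(C)C)co1 | intermediate
11 | (R)-4-benzyl-3-({4-[3-(triisopropylsilyloxy)propyl]furan-2-yl}acetyl)-1,3-oxazolidin-2-one | O=C(Cc1cc(CCCO[Si](C(C)C)(C(C)C)C(C)C)co1)N1C(=O)OC[C@H]1Cc1ccccc1 | intermediate
12 | vanillin | COc1cc(C=O)ccc1O | starting material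
13 | 3-methoxy-4-(triisopropylsilyloxy)benzaldehyde | COc1cc(C=O)ccc1O[Si](C(C)C)(C(C)C)C(C)C | intermediate
14 | (Z)-dibutylboron enolate of imide 11 | CCCCB(CCCC)O/C(=C\c1cc(CCCO[Si](C(C)C)(C(C)C)C(C)C)co1)N1C(=O)OC[C@H]1Cc1ccccc1 | intermediate
15 | (R)-4-benzyl-3-[(2S,3R)-3-hydroxy-3-[3-methoxy-4-(triisopropylsilyloxy)phenyl]-2-{4-[3-(triisopropylsilyloxy)propyl]furan-2-yl}propanoyl]-1,3-oxazolidin-2-one | COc1cc([C@H](O)[C@H](C(=O)N2C(=O)OC[C@H]2Cc2ccccc2)c2cc(CCCO[Si](C(C)C)(C(C)C)C(C)C)co2)ccc1O[Si](C(C)C)(C(C)C)C(C)C | intermediate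
16 | (1R,2S)-1-[3-methoxy-4-(triisopropylsilyloxy)phenyl]-2-{4-[3-(triisopropylsilyloxy)propyl]furan-2-yl}propane-1,3-diol | COc1cc([C@H](O)[C@H](CO)c2cc(CCCO[Si](C(C)C)(C(C)C)C(C)C)co2)ccc1O[Si](C(C)C)(C(C)C)C(C)C | intermediate
17 | (1R,2S)-1-[3-methoxy-4-(triisopropylsilyloxy)phenyl]-2-{4-[3-(triisopropylsilyloxy)propyl]furan-2-yl}-3-(trityloxy)propan-1-ol | COc1cc([C@H](O)[C@H](COC(c2ccccc2)(c2ccccc2)c2ccccc2)c2cc(CCCO[Si](C(C)C)(C(C)C)C(C)C)co2)ccc1O[Si](C(C)C)(C(C)C)C(C)C | intermediate
18 | trichloroethylene | ClC=C(Cl)Cl | starting material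
19 | (E)-1,2-dichlorovinyl ether of alcohol 17 (1R,2S) | COc1cc([C@H](O/C(Cl)=C\Cl)[C@H](COC(c2ccccc2)(c2ccccc2)c2ccccc2)c2cc(CCCO[Si](C(C)C)(C(C)C)C(C)C)co2)ccc1O[Si](C(C)C)(C(C)C)C(C)C | intermediate
20 | lithium alkynyl ether (lithium acetylide of 21) | COc1cc([C@H](OC#C[Li])[C@H](COC(c2ccccc2)(c2ccccc2)c2ccccc2)c2cc(CCCO[Si](C(C)C)(C(C)C)C(C)C)co2)ccc1O[Si](C(C)C)(C(C)C)C(C)C | intermediate
21 | (1R,2S)-1-[3-methoxy-4-(triisopropylsilyloxy)phenyl]-2-{4-[3-(triisopropylsilyloxy)propyl]furan-2-yl}-3-(trityloxy)propyl ethynyl ether (key-step precursor) | COc1cc([C@H](OC#C)[C@H](COC(c2ccccc2)(c2ccccc2)c2ccccc2)c2cc(CCCO[Si](C(C)C)(C(C)C)C(C)C)co2)ccc1O[Si](C(C)C)(C(C)C)C(C)C | intermediate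
22 | 2,3-dihydrofuro-fused oxepine (O bridging C6 and C7; C7=C7a, C3a=C4, C5=C6), 2R,3S | COc1cc([C@@H]2OC3=COC=C(CCCO[Si](C(C)C)(C(C)C)C(C)C)C=C3[C@H]2COC(c2ccccc2)(c2ccccc2)c2ccccc2)ccc1O[Si](C(C)C)(C(C)C)C(C)C | intermediate
23 | (2R,3S)-2-[3-methoxy-4-(triisopropylsilyloxy)phenyl]-5-[3-(triisopropylsilyloxy)propyl]-3-(trityloxymethyl)-2,3-dihydro-1-benzofuran-7-ol (key-step product) | COc1cc([C@@H]2Oc3c(O)cc(CCCO[Si](C(C)C)(C(C)C)C(C)C)cc3[C@H]2COC(c2ccccc2)(c2ccccc2)c2ccccc2)ccc1O[Si](C(C)C)(C(C)C)C(C)C | intermediate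
24 | (2R,3S)-7-methoxy-2-[3-methoxy-4-(triisopropylsilyloxy)phenyl]-5-[3-(triisopropylsilyloxy)propyl]-3-(trityloxymethyl)-2,3-dihydro-1-benzofuran | COc1cc([C@@H]2Oc3c(OC)cc(CCCO[Si](C(C)C)(C(C)C)C(C)C)cc3[C@H]2COC(c2ccccc2)(c2ccccc2)c2ccccc2)ccc1O[Si](C(C)C)(C(C)C)C(C)C | intermediate
25 | {(2R,3S)-7-methoxy-2-[3-methoxy-4-(triisopropylsilyloxy)phenyl]-5-[3-(triisopropylsilyloxy)propyl]-2,3-dihydro-1-benzofuran-3-yl}methanol | COc1cc([C@@H]2Oc3c(OC)cc(CCCO[Si](C(C)C)(C(C)C)C(C)C)cc3[C@H]2CO)ccc1O[Si](C(C)C)(C(C)C)C(C)C | intermediate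
26 | p-coumaric acid | O=C(O)/C=C/c1ccc(O)cc1 | starting material
27 | tert-butyldimethylsilyl (E)-3-[4-(tert-butyldimethylsilyloxy)phenyl]prop-2-enoate | CC(C)(C)[Si](C)(C)OC(=O)/C=C/c1ccc(O[Si](C)(C)C(C)(C)C)cc1 | intermediate
28 | (E)-3-[4-(tert-butyldimethylsilyloxy)phenyl]prop-2-enoic acid | O=C(O)/C=C/c1ccc(O[Si](C)(C)C(C)(C)C)cc1 | intermediate
29 | {(2R,3S)-7-methoxy-2-[3-methoxy-4-(triisopropylsilyloxy)phenyl]-5-[3-(triisopropylsilyloxy)propyl]-2,3-dihydro-1-benzofuran-3-yl}methyl (E)-3-[4-(tert-butyldimethylsilyloxy)phenyl]prop-2-enoate | COc1cc([C@@H]2Oc3c(OC)cc(CCCO[Si](C(C)C)(C(C)C)C(C)C)cc3[C@H]2COC(=O)/C=C/c2ccc(O[Si](C)(C)C(C)(C)C)cc2)ccc1O[Si](C(C)C)(C(C)C)C(C)C | intermediate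
30 | [(2R,3S)-2-(4-hydroxy-3-methoxyphenyl)-5-(3-hydroxypropyl)-7-methoxy-2,3-dihydro-1-benzofuran-3-yl]methyl (E)-3-(4-hydroxyphenyl)prop-2-enoate | COc1cc([C@@H]2Oc3c(OC)cc(CCCO)cc3[C@H]2COC(=O)/C=C/c2ccc(O)cc2)ccc1O | target

Total step count: 16
Longest linear sequence: 14 (steps 1–5, 7–13, 15, 16)

Steps most likely to fail

1. Step 11 (gold benzannulation). Once gold has activated the ynol ether it behaves as a ketene-oxonium. Heterolysis of the benzylic C2–O bond next to the electron-rich aryl ring may then compete with furan attack, which would cost material or erode the configuration at C2. Traces of water would hydrate the ynol ether to an acetate. The fallback redesigns the substrate, not the catalyst. It sets out from 21. One-pot exchange of the aryl silyl ether for a pivalate (TBAF, THF, −78 °C, then PivCl) should give pivalate-capped ethynyl ether F1, whose para oxygen no longer stabilises a benzylic cation. The gold cycloisomerisation run on F1 should give the C7 phenol F2. Methylation (MeI, K2CO3, acetone) should give methyl ether F3. Methanolysis of the pivalate (NaOMe, MeOH) should give guaiacyl phenol F4, and silylation (TIPSCl, imidazole) rejoins the route at 24.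

2. Step 10 (ynol ether formation). Addition of the hindered secondary benzylic alkoxide to dichloroacetylene may be slow. The potassium alkoxide would then sit at room temperature, where base-induced degradation and intermolecular silyl transfer from the aryl silyl ether can set in. The fallback assembles the two alkyne carbons from two one-carbon pieces and needs no potassium alkoxide. It sets out from 17. Formylation (acetic formic anhydride, pyridine, 0 °C) should give formate F5. Ramirez-type dichloromethylenation of the formate carbonyl (PPh3, CCl4, THF, 60 °C) should give 2,2-dichlorovinyl ether F6. n-BuLi (2.2 equiv, THF, −78 °C) should convert F6 by elimination and Cl–Li exchange into lithium alkynyl ether 20, which methanol protonates to 21.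

3. Step 3 (one-carbon homologation). The TosMIC adduct of an aldehyde can lose sulfinate to give the 5-substituted oxazole instead of opening towards the nitrile, and the electron-rich furfural can condense under the strongly basic conditions. The fallback is an Arndt–Eistert homologation at the acid oxidation level. It sets out from 6. Pinnick oxidation (NaClO2, NaH2PO4, 2-methyl-2-butene, t-BuOH/H2O) should give furoic acid F7. Activation (i-BuOCOCl, N-methylmorpholine, THF, −15 °C) and trimethylsilyldiazomethane should give diazoketone F8. Silver-catalysed Wolff rearrangement in aqueous THF (AgOBz, Et3N) should give acid 8, so that steps 3 and 4 are both replaced.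

Further compounds
F1 | step 11 | 4-[(1R,2S)-1-(ethynyloxy)-2-{4-[3-(triisopropylsilyloxy)propyl]furan-2-yl}-3-(trityloxy)propyl]-2-methoxyphenyl pivalate | COc1cc([C@H](OC#C)[C@H](COC(c2ccccc2)(c2ccccc2)c2ccccc2)c2cc(CCCO[Si](C(C)C)(C(C)C)C(C)C)co2)ccc1OC(=O)C(C)(C)C
F2 | step 11 | 4-{(2R,3S)-7-hydroxy-5-[3-(triisopropylsilyloxy)propyl]-3-(trityloxymethyl)-2,3-dihydro-1-benzofuran-2-yl}-2-methoxyphenyl pivalate | COc1cc([C@@H]2Oc3c(O)cc(CCCO[Si](C(C)C)(C(C)C)C(C)C)cc3[C@H]2COC(c2ccccc2)(c2ccccc2)c2ccccc2)ccc1OC(=O)C(C)(C)C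
F3 | step 11 | 4-{(2R,3S)-7-methoxy-5-[3-(triisopropylsilyloxy)propyl]-3-(trityloxymethyl)-2,3-dihydro-1-benzofuran-2-yl}-2-methoxyphenyl pivalate | COc1cc([C@@H]2Oc3c(OC)cc(CCCO[Si](C(C)C)(C(C)C)C(C)C)cc3[C@H]2COC(c2ccccc2)(c2ccccc2)c2ccccc2)ccc1OC(=O)C(C)(C)C
F4 | step 11 | 4-{(2R,3S)-7-methoxy-5-[3-(triisopropylsilyloxy)propyl]-3-(trityloxymethyl)-2,3-dihydro-1-benzofuran-2-yl}-2-methoxyphenol | COc1cc([C@@H]2Oc3c(OC)cc(CCCO[Si](C(C)C)(C(C)C)C(C)C)cc3[C@H]2COC(c2ccccc2)(c2ccccc2)c2ccccc2)ccc1O
F5 | step 10 | (1R,2S)-1-[3-methoxy-4-(triisopropylsilyloxy)phenyl]-2-{4-[3-(triisopropylsilyloxy)propyl]furan-2-yl}-3-(trityloxy)propyl formate | COc1cc([C@H](OC=O)[C@H](COC(c2ccccc2)(c2ccccc2)c2ccccc2)c2cc(CCCO[Si](C(C)C)(C(C)C)C(C)C)co2)ccc1O[Si](C(C)C)(C(C)C)C(C)C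
F6 | step 10 | (1R,2S)-1-[3-methoxy-4-(triisopropylsilyloxy)phenyl]-2-{4-[3-(triisopropylsilyloxy)propyl]furan-2-yl}-3-(trityloxy)propyl 2,2-dichlorovinyl ether | COc1cc([C@H](OC=C(Cl)Cl)[C@H](COC(c2ccccc2)(c2ccccc2)c2ccccc2)c2cc(CCCO[Si](C(C)C)(C(C)C)C(C)C)co2)ccc1O[Si](C(C)C)(C(C)C)C(C)C
F7 | step 3 | 4-[3-(triisopropylsilyloxy)propyl]furan-2-carboxylic acid | O=C(O)c1cc(CCCO[Si](C(C)C)(C(C)C)C(C)C)co1
F8 | step 3 | 2-diazo-1-{4-[3-(triisopropylsilyloxy)propyl]furan-2-yl}ethan-1-one | [N-]=[N+]=CC(=O)c1cc(CCCO[Si](C(C)C)(C(C)C)C(C)C)co1
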